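C3–C6 of the target are the C2-symmetric tetraol of D-mannitol, and C7 sits in a 1,4-dioxygenated E-ene, C7(O)–C8=C9–C10(O), at the edge of the all-cis tetrahydrofuran. The route therefore rests on the C7–O4 bond: Pd(0) ionises a trans-C9/C10 vinyl epoxide in an open-chain precursor and O4 closes the tetrahydrofuran on the far allyl terminus, which sets the contra-steric C7 centre by 1,4-chirality transfer, creates the E-C8=C9 alkene and frees O10 in one operation. The precursor is a mannitol-derived C1–C8 triol (two-directional vinylation of the bis-epoxide, terminus differentiation) joined to a C8–C12 vinyl epoxide by cross-metathesis.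

Key step: step 12

Remark: atoms are numbered C1–C12 along the target chain (C1 lactone carbonyl, C12 methyl; O4 tetrahydrofuran oxygen, O5 lactone oxygen); PMB = 4-methoxybenzyl, TBS = tert-butyldimethylsilyl; catalyst-bound species (π-allylpalladium, ruthenium carbenes, titanium tartrate complexes) are not numbered.

Step 1
Reactants: 1 3,4-O-isopropylidene-D-mannitol
Product: 2 3,4-O-isopropylidene-1,6-di-O-(4-toluenesulfonyl)-D-mannitol
Conditions: TsCl (2.1 equiv), pyridine, −15 °C to 0 °C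
Reagents that add atoms: 4-toluenesulfonyl chloride, Cc1ccc(cc1)S(=O)(=O)Cl
Why: Sulfonylation should be selective for the two primary hydroxyls over the hindered secondary ones next to the trans-acetonide, and no stereocentre is touched.

Step 2
Reactants: 2 3,4-O-isopropylidene-1,6-di-O-(4-toluenesulfonyl)-D-mannitol
Product: 3 1,2:5,6-dianhydro-3,4-O-isopropylidene-D-mannitol
Conditions: K2CO3, MeOH, 0 °C to rt
Reagents that add atoms: none
Why: Double intramolecular Williamson etherification (3-exo-tet) of the secondary alkoxides onto the primary tosylates closes both epoxides with retention, since no C–O bond at a stereocentre is broken.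

Step 3
Reactants: 3 1,2:5,6-dianhydro-3,4-O-isopropylidene-D-mannitol
Product: 5 (3R,4R,5R,6R)-4,5-(isopropylidenedioxy)octa-1,7-diene-3,6-diol, via bis-sulfonium betaine 4 (not isolated)
Conditions: Me3S+ I− (6 equiv), n-BuLi (5.8 equiv), THF, −10 °C to rt
Reagents that add atoms: trimethylsulfonium iodide, C[S+](C)C.[I-]
Why: Dimethylsulfonium methylide opens each terminal epoxide at CH2 and the betaine loses dimethyl sulfide by ylide-mediated elimination (one-carbon homologation of an epoxide to an allylic alcohol), so the four mannitol stereocentres become C3–C6 unchanged.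

Step 4
Reactants: 5 (3R,4R,5R,6R)-4,5-(isopropylidenedioxy)octa-1,7-diene-3,6-diol
Product: 6 (3R,4R,5R,6R)-4,5-(isopropylidenedioxy)-3,6-bis[(4-methoxybenzyl)oxy]octa-1,7-diene
Conditions: NaH, PMBCl, Bu4NI (cat.), DMF, 0 °C to rt
Reagents that add atoms: 4-methoxybenzyl chloride, COc1ccc(CCl)cc1
Why: Williamson etherification of both homotopic allylic alkoxides places a Pd-stable, non-migrating group on exactly the two oxygens (O3, O6) that end as free hydroxyls.

Step 5
Reactants: 6 (3R,4R,5R,6R)-4,5-(isopropylidenedioxy)-3,6-bis[(4-methoxybenzyl)oxy]octa-1,7-diene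
Product: 8 (3R,4R,5R,6R)-4,5-(isopropylidenedioxy)-3,6-bis[(4-methoxybenzyl)oxy]oct-7-en-1-ol, via B-alkyl-9-BBN borane 7 (not isolated)
Conditions: 9-BBN (0.9 equiv), THF, 0 °C to rt; then NaOH, H2O2, 0 °C
Reagents that add atoms: hydrogen peroxide, OO
Why: Anti-Markovnikov hydroboration–oxidation of one of the two homotopic vinyl groups differentiates the termini; the C2 axis means only one mono-adduct can form, the reaction is statistical, and unreacted 6 is recycled.

Step 6
Reactants: 8 (3R,4R,5R,6R)-4,5-(isopropylidenedioxy)-3,6-bis[(4-methoxybenzyl)oxy]oct-7-en-1-ol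
Product: 9 (3R,4S,5S,6R)-3,6-bis[(4-methoxybenzyl)oxy]oct-7-ene-1,4,5-triol
Conditions: 1 M aq. HCl, THF, 40 °C
Reagents that add atoms: none
Why: Acid hydrolysis of the isopropylidene acetal should free O4 and O5 while PMB ethers and the alkene survive dilute aqueous acid.

Step 7
Reactants: 10 (R)-but-3-yn-2-ol; 11 vinyl bromide
Product: 12 (R)-hex-5-en-3-yn-2-ol
Conditions: PdCl2(PPh3)2 (2 mol %), CuI (4 mol %), Et2NH, THF, 0 °C to rt
Reagents that add atoms: none
Why: Sonogashira coupling of the terminal alkyne with the vinyl halide, in which the carbinol stereocentre is a spectator.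

Step 8
Reactants: 12 (R)-hex-5-en-3-yn-2-ol
Product: 14 (2R,3E)-hexa-3,5-dien-2-ol, via cyclic alkenylaluminate 13 (not isolated)
Conditions: LiAlH4, THF, 0 °C to rt; then aq. NaOH work-up
Reagents that add atoms: none
Why: Hydroxyl-directed trans-hydroalumination of the propargylic alcohol followed by protonolysis should give only the E-alkene and leave the terminal vinyl group and the stereocentre untouched.

Step 9
Reactants: 14 (2R,3E)-hexa-3,5-dien-2-ol
Product: 15 (2R,3R,4R)-3,4-epoxyhex-5-en-2-ol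
Conditions: Ti(OiPr)4 (10 mol %), D-(−)-diisopropyl tartrate (12 mol %), t-BuOOH, 4 Å MS, CH2Cl2, −20 °C
Reagents that add atoms: tert-butyl hydroperoxide, CC(C)(C)OO
Why: Sharpless asymmetric epoxidation of the allylic (not the distal) alkene in the matched sense, D-(−)-tartrate and the (R)-carbinol directing oxygen to the same face, should give the erythro trans-epoxide with C3 and C4 both R.

Step 10
Reactants: 15 (2R,3R,4R)-3,4-epoxyhex-5-en-2-ol
Product: 16 tert-butyl{(1R)-1-[(2S,3R)-3-ethenyloxiran-2-yl]ethoxy}dimethylsilane (TBS ether of 15)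
Conditions: TBSCl, imidazole, DMF, 0 °C to rt
Reagents that add atoms: tert-butyldimethylsilyl chloride, CC(C)(C)[Si](C)(C)Cl
Why: Silylation under non-acidic conditions preserves the vinyl epoxide, and a silyl ether, unlike an ester, is not expected to shift to the C10 alkoxide generated in step 12.

Step 11
Reactants: 9 (3R,4S,5S,6R)-3,6-bis[(4-methoxybenzyl)oxy]oct-7-ene-1,4,5-triol; 16 TBS ether of 15 (3 equiv)
Product: 17 (3R,4S,5S,6R,7E,9R,10S,11R)-11-[(tert-butyldimethylsilyl)oxy]-9,10-epoxy-3,6-bis[(4-methoxybenzyl)oxy]dodec-7-ene-1,4,5-triol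
Conditions: Hoveyda–Grubbs II (5 mol %), CH2Cl2, 40 °C
Reagents that add atoms: none
Why: Olefin cross-metathesis of two terminal, allylically oxygenated alkenes joins C7 to C8 with loss of ethylene and thermodynamic E selectivity; free hydroxyls, ethers and the epoxide are tolerated by the ruthenium carbene.

Step 12
Reactants: 17 (3R,4S,5S,6R,7E,9R,10S,11R)-11-[(tert-butyldimethylsilyl)oxy]-9,10-epoxy-3,6-bis[(4-methoxybenzyl)oxy]dodec-7-ene-1,4,5-triol
Product: 18 (3R,4S,5R,6S,7S,8E,10S,11R)-11-[(tert-butyldimethylsilyl)oxy]-4,7-epoxy-3,6-bis[(4-methoxybenzyl)oxy]dodec-8-ene-1,5,10-triol (all-cis tetrahydrofuran)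
Conditions: Pd2(dba)3·CHCl3 (2.5 mol %), PPh3 (15 mol %), THF, 0 °C to rt
Reagents that add atoms: none
Why: Pd(0) opens the vinyl epoxide by anti ionisation at C9 to a syn,syn-(π-allyl)palladium cation carrying the C10 alkoxide, which takes the proton of O4–H, and the O4 alkoxide then attacks the far terminus C7 anti to palladium. The closest known reaction type is the intramolecular Tsuji–Trost allylic etherification of hydroxy vinyl epoxides (net syn 1,4-addition). The tetrahydrofuran is closed in a 5-exo mode on the allyl terminus (O4–C7). The one new stereocentre, C7 (S), is controlled by the configuration of the trans C9/C10 epoxide and the E geometry of C7=C8, because two inversions place the new C–O bond on the allyl face that the epoxide oxygen left; this transfer does not depend on the bias of the forming ring and so should deliver the contra-steric all-cis array, while C10 keeps its C–O bond and C8=C9 forms E from the syn,syn allyl. The step needs regioselectivity (C7, not C9) and chemoselectivity among three hydroxyls: O4 at C9 would need a seven-membered ring, O5 could only form an oxetane at C7 or a dihydropyran with a cis alkene at C9 that the syn,syn complex cannot offer, and O1 is remote. Low temperature and the tight ion pair should keep the C11 silyl ether in place and suppress β-hydride collapse of the zwitterion to an enone.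

Step 13
Reactants: 18 all-cis tetrahydrofuran triol
Product: 21 (2S,3R,3aR,7R,7aR)-2-[(1E,3S,4R)-4-[(tert-butyldimethylsilyl)oxy]-3-hydroxypent-1-en-1-yl]-3,7-bis[(4-methoxybenzyl)oxy]hexahydro-5H-furo[3,2-b]pyran-5-one, via hydroxy aldehyde 19 (not isolated), via lactol 20 (not isolated)
Conditions: TEMPO (0.2 equiv), PhI(OAc)2 (2.5 equiv), CH2Cl2, rt
Reagents that add atoms: none
Why: Oxoammonium (TEMPO) oxidation is selective for the primary alcohol, the aldehyde is trapped by the cis C5 hydroxyl as the six-membered lactol and this is oxidised on to the δ-lactone (oxidative lactonisation of a 1,5-diol); O4 is already an ether, so no γ-lactone can form.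

Step 14
Reactants: 21 bicyclic lactone with free C10 hydroxyl
Product: 22 (2S,3R,3aR,7R,7aR)-2-[(1E,3S,4R)-3-(benzoyloxy)-4-[(tert-butyldimethylsilyl)oxy]pent-1-en-1-yl]-3,7-bis[(4-methoxybenzyl)oxy]hexahydro-5H-furo[3,2-b]pyran-5-one
Conditions: BzCl, pyridine, DMAP (cat.), CH2Cl2, 0 °C
Reagents that add atoms: benzoyl chloride, O=C(Cl)c1ccccc1
Why: Acylation of the only free hydroxyl (C10) under mild amine base, which the β-alkoxy lactone should tolerate.

Step 15
Reactants: 22 C10 benzoate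
Product: 23 (2S,3R,3aR,7R,7aR)-2-[(1E,3S,4R)-3-(benzoyloxy)-4-hydroxypent-1-en-1-yl]-3,7-bis[(4-methoxybenzyl)oxy]hexahydro-5H-furo[3,2-b]pyran-5-one
Conditions: HF·pyridine, pyridine, THF, 0 °C to rt
Reagents that add atoms: none
Why: Fluoride-mediated desilylation under buffered, weakly acidic conditions should free O11 without benzoyl migration, lactone opening or loss of the PMB ethers.

Step 16
Reactants: 23 C11 alcohol
Product: 24 (2S,3R,3aR,7R,7aR)-2-[(1E,3S,4R)-4-acetoxy-3-(benzoyloxy)pent-1-en-1-yl]-3,7-bis[(4-methoxybenzyl)oxy]hexahydro-5H-furo[3,2-b]pyran-5-one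
Conditions: Ac2O, pyridine, DMAP (cat.), CH2Cl2, 0 °C
Reagents that add atoms: acetic anhydride, CC(=O)OC(C)=O
Why: Fast DMAP-catalysed acetylation of the single free hydroxyl (C11) should outpace any O10-to-O11 benzoyl shift.

Step 17
Reactants: 24 bis-PMB ether of the target
Product: 25 CNP0230210.1, (2S,3R,3aR,7R,7aR)-2-[(1E,3S,4R)-4-acetoxy-3-(benzoyloxy)pent-1-en-1-yl]-3,7-dihydroxyhexahydro-5H-furo[3,2-b]pyran-5-one
Conditions: DDQ (3 equiv), CH2Cl2/pH 7 buffer (10:1), 0 °C to rt
Reagents that add atoms: none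
Why: Oxidative cleavage of both 4-methoxybenzyl ethers (benzylic hydride abstraction, hydrolysis of the oxocarbenium ion) under neutral conditions should release O3–H and O6–H and leave the two esters, the β-hydroxy lactone and the allylic C–O bonds intact.

Compound list
1 | 3,4-O-isopropylidene-D-mannitol | OC[C@@H](O)[C@H]1OC(C)(C)O[C@@H]1[C@H](O)CO | starting material
2 | 3,4-O-isopropylidene-1,6-di-O-(4-toluenesulfonyl)-D-mannitol | Cc1ccc(cc1)S(=O)(=O)OC[C@@H](O)[C@H]2OC(C)(C)O[C@@H]2[C@H](O)COS(=O)(=O)c3ccc(C)cc3 | intermediate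
3 | 1,2:5,6-dianhydro-3,4-O-isopropylidene-D-mannitol | C1O[C@H]1[C@H]2OC(C)(C)O[C@@H]2[C@H]3CO3 | intermediate
4 | (3R,4R,5R,6R)-1,8-bis(dimethylsulfonio)-4,5-(isopropylidenedioxy)octane-3,6-diolate (bis-sulfonium betaine, not isolated) | C[S+](C)CC[C@@H]([O-])[C@H]1OC(C)(C)O[C@@H]1[C@H]([O-])CC[S+](C)C | intermediate
5 | (3R,4R,5R,6R)-4,5-(isopropylidenedioxy)octa-1,7-diene-3,6-diol | C=C[C@@H](O)[C@H]1OC(C)(C)O[C@@H]1[C@H](O)C=C | intermediate
6 | (3R,4R,5R,6R)-4,5-(isopropylidenedioxy)-3,6-bis[(4-methoxybenzyl)oxy]octa-1,7-diene | C=C[C@@H](OCc1ccc(OC)cc1)[C@H]2OC(C)(C)O[C@@H]2[C@H](OCc3ccc(OC)cc3)C=C | intermediate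
7 | 9-[(3R,4R,5R,6R)-4,5-(isopropylidenedioxy)-3,6-bis[(4-methoxybenzyl)oxy]oct-7-en-1-yl]-9-borabicyclo[3.3.1]nonane (not isolated) | C(CB1C2CCCC1CCC2)[C@@H](OCc3ccc(OC)cc3)[C@H]4OC(C)(C)O[C@@H]4[C@H](OCc5ccc(OC)cc5)C=C | intermediate
8 | (3R,4R,5R,6R)-4,5-(isopropylidenedioxy)-3,6-bis[(4-methoxybenzyl)oxy]oct-7-en-1-ol | OCC[C@@H](OCc1ccc(OC)cc1)[C@H]2OC(C)(C)O[C@@H]2[C@H](OCc3ccc(OC)cc3)C=C | intermediate
9 | (3R,4S,5S,6R)-3,6-bis[(4-methoxybenzyl)oxy]oct-7-ene-1,4,5-triol | OCC[C@@H](OCc1ccc(OC)cc1)[C@@H](O)[C@H](O)[C@H](OCc2ccc(OC)cc2)C=C | intermediate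
10 | (R)-but-3-yn-2-ol | C[C@@H](O)C#C | starting material
11 | vinyl bromide (bromoethene) | BrC=C | starting material
12 | (R)-hex-5-en-3-yn-2-ol | C[C@@H](O)C#CC=C | intermediate
13 | lithium (5R)-3-ethenyl-2,2-dihydrido-5-methyl-2,5-dihydro-1,2-oxaluminol-2-uide (cyclic alkenylaluminate, not isolated) | C[C@H]1O[AlH2-]C(C=C)=C1.[Li+] | intermediate
14 | (2R,3E)-hexa-3,5-dien-2-ol | C[C@@H](O)/C=C/C=C | intermediate
15 | (2R,3R,4R)-3,4-epoxyhex-5-en-2-ol, i.e. (1R)-1-[(2R,3R)-3-ethenyloxiran-2-yl]ethanol | C[C@@H](O)[C@H]1O[C@@H]1C=C | intermediate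
16 | tert-butyl{(1R)-1-[(2S,3R)-3-ethenyloxiran-2-yl]ethoxy}dimethylsilane | C[C@@H](O[Si](C)(C)C(C)(C)C)[C@H]1O[C@@H]1C=C | intermediate
17 | (3R,4S,5S,6R,7E,9R,10S,11R)-11-[(tert-butyldimethylsilyl)oxy]-9,10-epoxy-3,6-bis[(4-methoxybenzyl)oxy]dodec-7-ene-1,4,5-triol | OCC[C@@H](OCc1ccc(OC)cc1)[C@@H](O)[C@H](O)[C@H](OCc2ccc(OC)cc2)/C=C/[C@H]3O[C@@H]3[C@@H](C)O[Si](C)(C)C(C)(C)C | intermediate
18 | (3R,4S,5R,6S,7S,8E,10S,11R)-11-[(tert-butyldimethylsilyl)oxy]-4,7-epoxy-3,6-bis[(4-methoxybenzyl)oxy]dodec-8-ene-1,5,10-triol (all-cis tetrahydrofuran) | C[C@@H](O[Si](C)(C)C(C)(C)C)[C@@H](O)/C=C/[C@@H]1O[C@H]([C@H](OCc2ccc(OC)cc2)CCO)[C@H](O)[C@@H]1OCc3ccc(OC)cc3 | intermediate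
19 | C1 aldehyde of 18 (hydroxy aldehyde with free C5 and C10 hydroxyls, not isolated) | C[C@@H](O[Si](C)(C)C(C)(C)C)[C@@H](O)/C=C/[C@@H]1O[C@H]([C@H](OCc2ccc(OC)cc2)CC=O)[C@H](O)[C@@H]1OCc3ccc(OC)cc3 | intermediate
20 | lactol of 19 (5-hydroxyhexahydro-5H-furo[3,2-b]pyran, both C1 epimers, not isolated) | C[C@@H](O[Si](C)(C)C(C)(C)C)[C@@H](O)/C=C/[C@@H]1O[C@H]2[C@H](OC(O)C[C@H]2OCc3ccc(OC)cc3)[C@@H]1OCc4ccc(OC)cc4 | intermediate
21 | (2S,3R,3aR,7R,7aR)-2-[(1E,3S,4R)-4-[(tert-butyldimethylsilyl)oxy]-3-hydroxypent-1-en-1-yl]-3,7-bis[(4-methoxybenzyl)oxy]hexahydro-5H-furo[3,2-b]pyran-5-one | C[C@@H](O[Si](C)(C)C(C)(C)C)[C@@H](O)/C=C/[C@@H]1O[C@H]2[C@H](OC(=O)C[C@H]2OCc3ccc(OC)cc3)[C@@H]1OCc4ccc(OC)cc4 | intermediate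
22 | (2S,3R,3aR,7R,7aR)-2-[(1E,3S,4R)-3-(benzoyloxy)-4-[(tert-butyldimethylsilyl)oxy]pent-1-en-1-yl]-3,7-bis[(4-methoxybenzyl)oxy]hexahydro-5H-furo[3,2-b]pyran-5-one | C[C@@H](O[Si](C)(C)C(C)(C)C)[C@@H](OC(=O)c5ccccc5)/C=C/[C@@H]1O[C@H]2[C@H](OC(=O)C[C@H]2OCc3ccc(OC)cc3)[C@@H]1OCc4ccc(OC)cc4 | intermediate
23 | (2S,3R,3aR,7R,7aR)-2-[(1E,3S,4R)-3-(benzoyloxy)-4-hydroxypent-1-en-1-yl]-3,7-bis[(4-methoxybenzyl)oxy]hexahydro-5H-furo[3,2-b]pyran-5-one | C[C@@H](O)[C@@H](OC(=O)c5ccccc5)/C=C/[C@@H]1O[C@H]2[C@H](OC(=O)C[C@H]2OCc3ccc(OC)cc3)[C@@H]1OCc4ccc(OC)cc4 | intermediate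
24 | (2S,3R,3aR,7R,7aR)-2-[(1E,3S,4R)-4-acetoxy-3-(benzoyloxy)pent-1-en-1-yl]-3,7-bis[(4-methoxybenzyl)oxy]hexahydro-5H-furo[3,2-b]pyran-5-one | CC(=O)O[C@H](C)[C@H](/C=C/[C@@H]1O[C@H]2[C@H](OC(=O)C[C@H]2OCc3ccc(OC)cc3)[C@@H]1OCc4ccc(OC)cc4)OC(=O)c5ccccc5 | intermediate
25 | CNP0230210.1, (2S,3R,3aR,7R,7aR)-2-[(1E,3S,4R)-4-acetoxy-3-(benzoyloxy)pent-1-en-1-yl]-3,7-dihydroxyhexahydro-5H-furo[3,2-b]pyran-5-one | CC(=O)O[C@H](C)[C@H](/C=C/[C@@H]1O[C@H]2[C@H](OC(=O)C[C@H]2O)[C@@H]1O)OC(=O)c1ccccc1 | target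

Total step count: 17 (13 on the main line, 4 for the side-chain fragment).
Longest linear sequence: 13 steps (1 → 2 → 3 → 5 → 6 → 8 → 9 → 17 → 18 → 21 → 22 → 23 → 24 → 25; steps 1–6 and 11–17).

Steps most likely to fail

Step 12 (key step). Closure onto the congested all-cis ring may be slower than collapse of the allylpalladium alkoxide by β-hydride elimination to a dienol or enone, or the C11 silyl group may shift to the transient C10 alkoxide. The fallback sets out from 17: the zwitterion is intercepted with CO2 (Pd(PPh3)4, CO2 1 atm, THF) to give, with net retention at C9, the trans vinyl cyclic carbonate F1. Methanolysis (K2CO3, MeOH, 0 °C) releases the threo-9,10-diol F2. PdCl2(MeCN)2 (THF, 0 °C) then closes the ring by syn oxypalladation of C7=C8 by O4 and syn loss of the C9 hydroxyl (syn-SN2′, 1,3-chirality transfer from C9 to C7), with no free alkoxide involved. This should give the same C7 configuration and E-C8=C9 alkene and returns to the route at 18.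

Step 11. Coupling of two allylically oxygenated alkenes may be slow, with ruthenium-induced opening or isomerisation of the vinyl epoxide and erosion of E/Z purity. The fallback sets out from 16 and 9 and takes the epoxide out of the metathesis step: 16 is first converted (Pd(PPh3)4, CO2, THF) into the vinyl cyclic carbonate F3, a robust metathesis partner. Cross-metathesis of 9 with F3 (Hoveyda–Grubbs II) gives the carbonate F1 described above. Decarboxylative ionisation of F1 with Pd(0) generates the same allylpalladium alkoxide as in step 12 and closes to 18, where the route is rejoined.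

Step 13. The allylic C10 carbinol may be oxidised to the enone before the lactol is consumed. The fallback sets out from 18 and reorders the endgame so that no allylic alcohol is free during the oxidation. The primary hydroxyl is silylated selectively (TBSCl, imidazole, CH2Cl2, −20 °C) to the C1 silyl ether F4. The C10 hydroxyl is benzoylated (BzCl, pyridine, 0 °C; the C5 hydroxyl on the concave face should react more slowly) to the benzoate F5. Both silyl ethers are removed (HF·pyridine, THF) to the triol F6. TEMPO/PhI(OAc)2 lactonisation of the 1,5-diol then gives 23, where the route is rejoined.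

Further compounds
F1 | step 12 | (3R,4S,5S,6R,7E)-9,10-O-carbonyl derivative of the threo-9,10-diol: trans-4,5-disubstituted 1,3-dioxolan-2-one with 11-OTBS, 3,6-bis(PMBO) and free 1,4,5-triol | OCC[C@@H](OCc1ccc(OC)cc1)[C@@H](O)[C@H](O)[C@H](OCc2ccc(OC)cc2)/C=C/[C@H]3OC(=O)O[C@@H]3[C@@H](C)O[Si](C)(C)C(C)(C)C
F2 | step 12 | (7E)-11-[(tert-butyldimethylsilyl)oxy]-3,6-bis[(4-methoxybenzyl)oxy]dodec-7-ene-1,4,5,9,10-pentol (9,10-threo, C9–O on the face of the former epoxide) | OCC[C@@H](OCc1ccc(OC)cc1)[C@@H](O)[C@H](O)[C@H](OCc2ccc(OC)cc2)/C=C/[C@@H](O)[C@H](O)[C@@H](C)O[Si](C)(C)C(C)(C)C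
F3 | step 11 | trans-4-ethenyl-5-[(1R)-1-[(tert-butyldimethylsilyl)oxy]ethyl]-1,3-dioxolan-2-one (from 16 with retention at both ring carbons) | C=C[C@H]1OC(=O)O[C@@H]1[C@@H](C)O[Si](C)(C)C(C)(C)C
F4 | step 13 | 1-O-TBS ether of 18 (free C5 and C10 hydroxyls) | C[C@@H](O[Si](C)(C)C(C)(C)C)[C@@H](O)/C=C/[C@@H]1O[C@H]([C@H](OCc2ccc(OC)cc2)CCO[Si](C)(C)C(C)(C)C)[C@H](O)[C@@H]1OCc3ccc(OC)cc3
F5 | step 13 | 10-O-benzoate of F4 (free C5 hydroxyl) | C[C@@H](O[Si](C)(C)C(C)(C)C)[C@@H](OC(=O)c4ccccc4)/C=C/[C@@H]1O[C@H]([C@H](OCc2ccc(OC)cc2)CCO[Si](C)(C)C(C)(C)C)[C@H](O)[C@@H]1OCc3ccc(OC)cc3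
F6 | step 13 | 10-O-benzoyl-1,5,11-triol (both silyl ethers of F5 removed) | C[C@@H](O)[C@@H](OC(=O)c4ccccc4)/C=C/[C@@H]1O[C@H]([C@H](OCc2ccc(OC)cc2)CCO)[C@H](O)[C@@H]1OCc3ccc(OC)cc3
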